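Abbreviation used throughout: TBS = tert-butyldimethylsilyl, TBSO = its ether.

## Analysis of the target

Target 19 (C30H22O8) is a formal dehydrodimer of a trihydroxychalcone. A 7-hydroxychroman-4-one (benzo ring A, pyranone ring C) carries a 4-hydroxyphenyl group (ring B) at C2. At C3 it carries a phenol ring (ring D), bonded through the carbon ortho to its hydroxyl, which bears para to that hydroxyl an (E)-enone ending in a 2,4-dihydroxybenzoyl ring (ring E).

The only stereocentres are C2 (R) and C3 (S) of ring C. They are adjacent, the two aryl groups are trans and diequatorial, and this is the more stable relative configuration. C3-H is benzylic and alpha to the C4 ketone, so C3 equilibrates readily and the real stereochemical task is the absolute configuration at C2.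

C2 is fragile as well. The C3 enolate can expel O1 to give an achiral alpha-aryl chalcone, and a phenoxide on ring B can open the C2-O1 bond through a quinone methide, so bases racemise the compound. The phenol of ring D lies next to the C4 ketone and can dehydrate to a fused benzofuran under acid. The chalcone, with its free ortho hydroxyl on ring E, can close to a second flavanone, and the enone forbids hydrogenolysis and strong nucleophiles.

The feature the route exploits is the C2-C3 bond of ring C. C2 carries O1, ring B and one hydrogen, exactly as the benzylic carbon of an aryl benzyl ether does. C3 carries an aryl group (ring D) and an acyl group (C4), exactly as a donor/acceptor carbene does.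

The difficulty is therefore to make the crowded C2-C3 and C3-aryl bonds and to fix C2 without passing through conditions that open ring C, and to finish five phenols and the chalcone near neutrality.

## Retrosynthetic reasoning

**19 from 18.** The last cut is through the five O-Si bonds of 18. One protecting group on all five phenols means one buffered fluoride treatment at the end. That is the mildest way to release a product that tolerates neither base (opening of ring C, closure of the chalcone) nor hot acid (benzofuran formation).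

**18 from 13 and 17.** The enone is cut at its C=C bond, giving aldehyde 13 on ring D and the acyl-stabilised ylide 17 that carries ring E. The bond is cut here and not by an aldol condensation, because the aqueous base of a chalcone condensation would open ring C. A stabilised ylide is not basic enough to enolise C3, gives the E-alkene by its nature, and joins the two halves convergently after both stereocentres exist.

**13 from 12.** The aldehyde of 13 is carried as the dioxolane of 12. A free aldehyde would condense with the enolates used earlier and could intercept the carbenoid of the key step. The acetal costs one step on and one off, and its removal by dilute aqueous acid also leaves C3 at its trans equilibrium.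

**12 from 10 (key disconnection).** Ring C is cut at C2-C3. This is the one ring bond whose cleavage removes the ring and both stereocentres at once, leaving an acyclic, achiral diazo ketone 10.

- In 10, C3 is the diazo carbon between the ring-D aryl group and the ring-A ketone.
- C2 is the CH2 of a 4-siloxybenzyl ether on the ring-A oxygen, so what looks like a protecting group is in fact ring B and C2.
- The forward reaction must insert the carbenoid carbon into one of the two enantiotopic benzylic hydrogens under control of a chiral dirhodium carboxylate, which sets C2.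
- C3 is then allowed to relax from the kinetic mixture containing the cis epimer 11 to the trans compound 12.
- The phenol oxygen of ring D must carry silicon and not an alkyl group, so that it offers no competing C-H bond five atoms from the carbenoid.

**10 from 9.** The diazo group is put on the doubly activated methylene of deoxybenzoin 9 by diazo transfer from a sulfonyl azide. This is reliable for benzyl aryl ketones and needs only an amidine base.

**9 from 5 and 8.** Deoxybenzoin 9 is cut at the bond between its methylene carbon and ring D, giving methyl ketone 5 and aryl bromide 8, joined by palladium-catalysed ketone arylation. This is preferred to a Friedel-Crafts acylation of a resorcinol, whose Lewis acid would strip the silyl groups and cyclise a 2-oxybenzyl ketone to a benzofuran. It also places the bromine of 8 exactly where the commercial phenol 6 has it.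

**Feedstocks.**
- Ketone 5 comes from 2 and benzyl alcohol 4 by etherification of the hydrogen-bonded phenol under neutral redox-condensation conditions.
- 2 comes from 1 by silylation of the free para phenol, and 4 from aldehyde 3 by reduction.
- Bromide 8 comes from 6 through silyl ether 7 and acetal formation.
- Ylide 17 comes from chloroketone 14 through bis-silyl ether 15 and phosphonium salt 16.

## Alternatives that were turned down

**Alternative 1:** the textbook route. Disconnection of O1-C2 and C2-C3 together, back to aldehyde 3 and the 2-hydroxydeoxybenzoin A1. The forward key step is an amine-mediated aldol condensation to the alpha-aryl chalcone A2, followed by six-ring oxa-Michael closure to the chromanone of 12. It was turned down because the closure runs through the achiral A2 under fully reversible conditions. The trans relative configuration comes for free, but the product is racemic, and any chiral catalyst works against an equilibrium that erases C2. The route would need a resolution, and A1 still has to be made by the same arylation used here.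

**Alternative 2:** disconnection of the bond between C2 and ring B, back to the isoflavone A3 and an arylboron reagent for ring B. The forward key step is an asymmetric 1,4-addition catalysed by monovalent rhodium or divalent palladium, with protonation setting C3. It was turned down for three reasons. The enone of A3 carries a bulky ortho-substituted aryl group on its alpha carbon, so the metal enolate would be fully substituted, and the conjugate additions that work on chromones have been shown only where C3 is unsubstituted. The aqueous base they need is the condition under which ring C opens. And A3 is made from A1 plus a one-carbon unit, so it costs more steps than the diazo ketone 10.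

**Alternative 3:** the biomimetic route. Disconnection of the C3-ring D bond and O1-C2, back to two molecules of the chalcone A4. The forward key step is a one-electron oxidation: the phenoxyl radical of one A4 couples through its alpha carbon with the position ortho to the phenol of a second, and the resulting quinone methide A5 is trapped by the ring-A hydroxyl. It was turned down on three counts. The radical has spin density at oxygen, at both ortho carbons, at the ipso carbon and at the alpha carbon, so the required pairing is one of many. A5 can equally be trapped by the neighbouring ring-D phenol, giving the isomeric dihydrobenzofuran A6. And nothing in the flask controls the absolute configuration.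

Key step: step 8

Assumption: 1, 3, 6 and 14 are taken as catalogue compounds. The sense of induction of Rh2(S-PTTL)4 (dirhodium tetrakis[N-phthaloyl-(S)-tert-leucinate], divalent rhodium) in step 8 is assumed to give the 2R series; should it give 2S, the mirror-image catalyst Rh2(R-PTTL)4 is used with nothing else changed.

## Route

Step 1
Reactants: 1 1-(2,4-dihydroxyphenyl)ethan-1-one
Product: 2 1-(4-(TBSO)-2-hydroxyphenyl)ethan-1-one
Conditions: TBSCl (1.05 equiv), imidazole, CH2Cl2, 0 °C
Reagents that add atoms: tert-butyldimethylsilyl chloride (TBSCl), CC(C)(C)[Si](C)(C)Cl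
Why: Selective silylation; the para hydroxyl is free and the more nucleophilic one, while the ortho hydroxyl is tied up in a hydrogen bond to the ketone and stays behind.

Step 2
Reactants: 3 4-(TBSO)benzaldehyde
Product: 4 (4-(TBSO)phenyl)methanol
Conditions: NaBH4, EtOH/THF, 0 °C
Reagents that add atoms: none
Why: Borohydride reduction of an aryl aldehyde; the aryl silyl ether should survive the short, cold reaction.

Step 3
Reactants: 2 1-(4-(TBSO)-2-hydroxyphenyl)ethan-1-one; 4 (4-(TBSO)phenyl)methanol
Product: 5 1-(4-(TBSO)-2-((4-(TBSO)benzyl)oxy)phenyl)ethan-1-one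
Conditions: PPh3, DIAD, THF, 0 to 23 °C
Reagents that add atoms: none
Why: Mitsunobu etherification; the ortho-acyl phenol is acidic enough to be the pronucleophile, and the neutral conditions avoid the carbonate bases that strip phenolic silyl ethers and could C-alkylate the ketone.

Step 4
Reactants: 6 3-bromo-4-hydroxybenzaldehyde
Product: 7 3-bromo-4-(TBSO)benzaldehyde
Conditions: TBSCl, imidazole, DMF, 23 °C
Reagents that add atoms: tert-butyldimethylsilyl chloride (TBSCl), CC(C)(C)[Si](C)(C)Cl
Why: Standard phenol silylation; silicon is chosen for this oxygen because it offers the later carbenoid no O-CH bond.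

Step 5
Reactants: 7 3-bromo-4-(TBSO)benzaldehyde
Product: 8 (2-bromo-4-(1,3-dioxolan-2-yl)phenoxy)(tert-butyl)dimethylsilane
Conditions: (TMSOCH2)2, TMSOTf (cat.), CH2Cl2, -78 °C
Reagents that add atoms: 1,2-bis(trimethylsilyloxy)ethane, C[Si](C)(C)OCCO[Si](C)(C)C
Why: Aprotic acetalisation with a bis-silyl glycol and catalytic silyl triflate (Noyori conditions); it works at low temperature without free acid or alcohol, so the aryl silyl ether is safe.

Step 6
Reactants: 5 1-(4-(TBSO)-2-((4-(TBSO)benzyl)oxy)phenyl)ethan-1-one; 8 (2-bromo-4-(1,3-dioxolan-2-yl)phenoxy)(tert-butyl)dimethylsilane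
Product: 9 1-(4-(TBSO)-2-((4-(TBSO)benzyl)oxy)phenyl)-2-(2-(TBSO)-5-(1,3-dioxolan-2-yl)phenyl)ethan-1-one
Conditions: Pd2(dba)3 (1.5 mol %), XPhos (4 mol %), K3PO4, toluene, 80 °C
Reagents that add atoms: none
Why: Palladium-catalysed alpha-arylation of a methyl ketone (zerovalent palladium, bulky biaryl phosphine) with a weak phosphate base. The ortho substituent of the bromide and the higher acidity of the product stop the reaction after one arylation, and the acetal hides the aldehyde from the enolate.

Step 7
Reactants: 9 1-(4-(TBSO)-2-((4-(TBSO)benzyl)oxy)phenyl)-2-(2-(TBSO)-5-(1,3-dioxolan-2-yl)phenyl)ethan-1-one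
Product: 10 2-diazo-1-(4-(TBSO)-2-((4-(TBSO)benzyl)oxy)phenyl)-2-(2-(TBSO)-5-(1,3-dioxolan-2-yl)phenyl)ethan-1-one
Conditions: p-ABSA, DBU, MeCN, 0 °C
Reagents that add atoms: 4-acetamidobenzenesulfonyl azide (p-ABSA), CC(=O)Nc1ccc(cc1)S(=O)(=O)N=[N+]=[N-]
Why: Regitz diazo transfer; the methylene between aryl and aroyl is acidic enough for an amidine base, and the enolate is trapped by the sulfonyl azide faster than it can do anything else.

Step 8
Reactants: 10 2-diazo-1-(4-(TBSO)-2-((4-(TBSO)benzyl)oxy)phenyl)-2-(2-(TBSO)-5-(1,3-dioxolan-2-yl)phenyl)ethan-1-one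
Product: 12 (2R,3S)-7-(TBSO)-2-(4-(TBSO)phenyl)-3-(2-(TBSO)-5-(1,3-dioxolan-2-yl)phenyl)chroman-4-one, via cis-(2R,3R)-epimer 11 (not isolated)
Conditions: Rh2(S-PTTL)4 (1 mol %), toluene, -40 °C, slow addition of 10 (0.01 M); then camphorsulfonic acid (10 mol %), CH2Cl2, 23 °C
Reagents that add atoms: none
Why: The rhodium carbenoid formed from 10 by loss of dinitrogen carries an aryl donor and an acyl acceptor; such carbenoids insert into C-H bonds through a concerted, asynchronous three-centre transition state with hydride-transfer character, which favours the OCH2 hydrogens because they are activated by the ether oxygen and by the electron-rich siloxyphenyl ring. The closest known reaction types are the conversion of 2-alkoxyphenyl alpha-diazoketones into chroman-4-ones by chiral dirhodium carboxylates, and the insertion of aryl-substituted carbenoids into benzylic ether C-H bonds that gives 2-aryl-2,3-dihydrobenzofurans with dirhodium tert-leucinate catalysts. Ring C is closed by forming the C2-C3 bond in a 1,6-insertion through a six-membered chair-like transition state; no 1,5-insertion can compete because the atom in that position is the ether oxygen and the neighbouring ring-D oxygen carries silicon and no O-CH bond. C2 is set by the catalyst, whose chiral pocket of phthalimido walls selects one of the two enantiotopic benzylic hydrogens and inserts with retention. C3 is set by the substrate: acid-catalysed enolisation of the first-formed mixture, which contains the cis epimer 11, funnels it to the trans isomer with both aryl groups equatorial, and the neutral enol, unlike an enolate, does not expel O1, so C2 is not touched. The selectivity the step needs is insertion over attack of the ether oxygen on the carbenoid (a five-membered oxonium ylide and 1,2-shift of the benzyl group to a benzofuranone); the aryl ether oxygen is a poor donor because its lone pair is shared with a ring that bears the acyl group, and the bulky carboxylate catalyst, the non-coordinating solvent and the low temperature push the same way. Slow addition at high dilution keeps intermolecular reactions of the carbenoid with the acetal or with a second diazo molecule down.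

Step 9
Reactants: 12 (2R,3S)-7-(TBSO)-2-(4-(TBSO)phenyl)-3-(2-(TBSO)-5-(1,3-dioxolan-2-yl)phenyl)chroman-4-one
Product: 13 4-(TBSO)-3-((2R,3S)-7-(TBSO)-2-(4-(TBSO)phenyl)-4-oxochroman-3-yl)benzaldehyde
Conditions: TsOH·H2O (cat.), THF/H2O, 23 °C
Reagents that add atoms: water, O
Why: Acid hydrolysis of an electron-rich aryl dioxolane is fast at room temperature; aryl silyl ethers tolerate dilute acid, and the medium keeps C3 at its trans equilibrium without generating the enolate that would endanger C2.

Step 10
Reactants: 14 2-chloro-1-(2,4-dihydroxyphenyl)ethan-1-one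
Product: 15 1-(2,4-bis(TBSO)phenyl)-2-chloroethan-1-one
Conditions: TBSOTf (2.2 equiv), 2,6-lutidine, CH2Cl2, -78 to 0 °C
Reagents that add atoms: tert-butyldimethylsilyl trifluoromethanesulfonate (TBSOTf), CC(C)(C)[Si](C)(C)OS(=O)(=O)C(F)(F)F
Why: The silyl triflate is strong enough for the hydrogen-bonded ortho phenol, and the hindered pyridine base, unlike imidazole, does not displace the reactive alpha-chloride.

Step 11
Reactants: 15 1-(2,4-bis(TBSO)phenyl)-2-chloroethan-1-one
Product: 17 1-(2,4-bis(TBSO)phenyl)-2-(triphenylphosphoranylidene)ethan-1-one, via phosphonium chloride 16 (not isolated)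
Conditions: PPh3, toluene, 80 °C; then Et3N, CH2Cl2, 0 °C
Reagents that add atoms: triphenylphosphine, c1ccc(cc1)P(c1ccccc1)c1ccccc1
Why: SN2 displacement of the phenacyl chloride by the phosphine gives salt 16, which is acidic enough for a tertiary amine to convert it into the acyl-stabilised ylide without touching the silyl ethers.

Step 12
Reactants: 13 4-(TBSO)-3-((2R,3S)-7-(TBSO)-2-(4-(TBSO)phenyl)-4-oxochroman-3-yl)benzaldehyde; 17 1-(2,4-bis(TBSO)phenyl)-2-(triphenylphosphoranylidene)ethan-1-one
Product: 18 (2R,3S)-3-(5-((E)-3-(2,4-bis(TBSO)phenyl)-3-oxoprop-1-en-1-yl)-2-(TBSO)phenyl)-7-(TBSO)-2-(4-(TBSO)phenyl)chroman-4-one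
Conditions: toluene, 90 °C
Reagents that add atoms: none
Why: Wittig olefination with a stabilised ylide, which reacts only with the aldehyde and not with the hindered C4 ketone and gives the E-enone under thermodynamic control. The ylide is far too weak a base to enolise C3, so neither stereocentre is at risk.

Step 13
Reactants: 18 (2R,3S)-3-(5-((E)-3-(2,4-bis(TBSO)phenyl)-3-oxoprop-1-en-1-yl)-2-(TBSO)phenyl)-7-(TBSO)-2-(4-(TBSO)phenyl)chroman-4-one
Product: 19 (2R,3S)-3-(5-((E)-3-(2,4-dihydroxyphenyl)-3-oxoprop-1-en-1-yl)-2-hydroxyphenyl)-7-hydroxy-2-(4-hydroxyphenyl)chroman-4-one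
Conditions: HF·pyridine, pyridine, THF, 0 to 23 °C
Reagents that add atoms: none
Why: Fluoride cleavage of aryl silyl ethers in a pyridine-buffered, slightly acidic medium releases the five phenols as neutral phenols and not as phenoxides, so the ring-opening paths at C2 and the closure of the chalcone are not switched on.

## Compound list

1 | 1-(2,4-dihydroxyphenyl)ethan-1-one | CC(=O)c1ccc(O)cc1O | starting material
2 | 1-(4-(TBSO)-2-hydroxyphenyl)ethan-1-one | CC(=O)c1ccc(O[Si](C)(C)C(C)(C)C)cc1O | intermediate
3 | 4-(TBSO)benzaldehyde | O=Cc1ccc(O[Si](C)(C)C(C)(C)C)cc1 | starting material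
4 | (4-(TBSO)phenyl)methanol | OCc1ccc(O[Si](C)(C)C(C)(C)C)cc1 | intermediate
5 | 1-(4-(TBSO)-2-((4-(TBSO)benzyl)oxy)phenyl)ethan-1-one | CC(=O)c1ccc(O[Si](C)(C)C(C)(C)C)cc1OCc1ccc(O[Si](C)(C)C(C)(C)C)cc1 | intermediate
6 | 3-bromo-4-hydroxybenzaldehyde | O=Cc1ccc(O)c(Br)c1 | starting material
7 | 3-bromo-4-(TBSO)benzaldehyde | O=Cc1ccc(O[Si](C)(C)C(C)(C)C)c(Br)c1 | intermediate
8 | (2-bromo-4-(1,3-dioxolan-2-yl)phenoxy)(tert-butyl)dimethylsilane | CC(C)(C)[Si](C)(C)Oc1ccc(C2OCCO2)cc1Br | intermediate
9 | 1-(4-(TBSO)-2-((4-(TBSO)benzyl)oxy)phenyl)-2-(2-(TBSO)-5-(1,3-dioxolan-2-yl)phenyl)ethan-1-one | O=C(Cc1cc(C2OCCO2)ccc1O[Si](C)(C)C(C)(C)C)c1ccc(O[Si](C)(C)C(C)(C)C)cc1OCc1ccc(O[Si](C)(C)C(C)(C)C)cc1 | intermediate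
10 | 2-diazo-1-(4-(TBSO)-2-((4-(TBSO)benzyl)oxy)phenyl)-2-(2-(TBSO)-5-(1,3-dioxolan-2-yl)phenyl)ethan-1-one | O=C(C(=[N+]=[N-])c1cc(C2OCCO2)ccc1O[Si](C)(C)C(C)(C)C)c1ccc(O[Si](C)(C)C(C)(C)C)cc1OCc1ccc(O[Si](C)(C)C(C)(C)C)cc1 | intermediate
11 | (2R,3R)-7-(TBSO)-2-(4-(TBSO)phenyl)-3-(2-(TBSO)-5-(1,3-dioxolan-2-yl)phenyl)chroman-4-one (cis epimer) | C1COC(O1)c1ccc(O[Si](C)(C)C(C)(C)C)c([C@H]2C(=O)c3ccc(O[Si](C)(C)C(C)(C)C)cc3O[C@H]2c2ccc(O[Si](C)(C)C(C)(C)C)cc2)c1 | intermediate
12 | (2R,3S)-7-(TBSO)-2-(4-(TBSO)phenyl)-3-(2-(TBSO)-5-(1,3-dioxolan-2-yl)phenyl)chroman-4-one | C1COC(O1)c1ccc(O[Si](C)(C)C(C)(C)C)c([C@@H]2C(=O)c3ccc(O[Si](C)(C)C(C)(C)C)cc3O[C@H]2c2ccc(O[Si](C)(C)C(C)(C)C)cc2)c1 | intermediate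
13 | 4-(TBSO)-3-((2R,3S)-7-(TBSO)-2-(4-(TBSO)phenyl)-4-oxochroman-3-yl)benzaldehyde | O=Cc1ccc(O[Si](C)(C)C(C)(C)C)c([C@@H]2C(=O)c3ccc(O[Si](C)(C)C(C)(C)C)cc3O[C@H]2c2ccc(O[Si](C)(C)C(C)(C)C)cc2)c1 | intermediate
14 | 2-chloro-1-(2,4-dihydroxyphenyl)ethan-1-one | O=C(CCl)c1ccc(O)cc1O | starting material
15 | 1-(2,4-bis(TBSO)phenyl)-2-chloroethan-1-one | O=C(CCl)c1ccc(O[Si](C)(C)C(C)(C)C)cc1O[Si](C)(C)C(C)(C)C | intermediate
16 | (2-(2,4-bis(TBSO)phenyl)-2-oxoethyl)triphenylphosphonium chloride | [Cl-].O=C(C[P+](c1ccccc1)(c1ccccc1)c1ccccc1)c1ccc(O[Si](C)(C)C(C)(C)C)cc1O[Si](C)(C)C(C)(C)C | intermediate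
17 | 1-(2,4-bis(TBSO)phenyl)-2-(triphenylphosphoranylidene)ethan-1-one | O=C(C=P(c1ccccc1)(c1ccccc1)c1ccccc1)c1ccc(O[Si](C)(C)C(C)(C)C)cc1O[Si](C)(C)C(C)(C)C | intermediate
18 | (2R,3S)-3-(5-((E)-3-(2,4-bis(TBSO)phenyl)-3-oxoprop-1-en-1-yl)-2-(TBSO)phenyl)-7-(TBSO)-2-(4-(TBSO)phenyl)chroman-4-one | O=C(/C=C/c1ccc(O[Si](C)(C)C(C)(C)C)c([C@@H]2C(=O)c3ccc(O[Si](C)(C)C(C)(C)C)cc3O[C@H]2c2ccc(O[Si](C)(C)C(C)(C)C)cc2)c1)c1ccc(O[Si](C)(C)C(C)(C)C)cc1O[Si](C)(C)C(C)(C)C | intermediate
19 | (2R,3S)-3-(5-((E)-3-(2,4-dihydroxyphenyl)-3-oxoprop-1-en-1-yl)-2-hydroxyphenyl)-7-hydroxy-2-(4-hydroxyphenyl)chroman-4-one | O=C(/C=C/c1ccc(O)c([C@@H]2C(=O)c3ccc(O)cc3O[C@H]2c2ccc(O)cc2)c1)c1ccc(O)cc1O | target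

## Step count and least certain steps

Total step count: 13. Longest linear sequence: 8 steps (steps 1, 3, 6, 7, 8, 9, 12, 13).

**Step 8 (key step).** The most likely failure is attack of the ring-A ether oxygen on the carbenoid, followed by a 1,2-shift of the benzyl group, which would divert material away from C-H insertion. The second is poor discrimination between the two enantiotopic benzylic hydrogens, because the ortho-substituted donor ring is twisted out of the carbenoid plane.

Fallback, from 9 and 3 back to 12:
- Hydrogenolysis of the siloxybenzyl ether of 9 (H2, palladium on carbon, EtOAc) should give the free ring-A phenol 1-(4-(TBSO)-2-hydroxyphenyl)-2-(2-(TBSO)-5-(1,3-dioxolan-2-yl)phenyl)ethan-1-one F1.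
- Condensation of F1 with aldehyde 3 (catalytic piperidine, toluene, molecular sieves, 80 °C; aldol condensation and six-ring oxa-Michael closure under thermodynamic control) should give the trans chromanone as a racemate, that is 12 together with its (2S,3R)-enantiomer F2.
- Chromatography on a chiral stationary phase delivers 12, and the route resumes at step 9.
- F2 can be returned to the racemate by amine-mediated opening and closing of ring C and resolved again.

**Step 6.** The phenolic silyl ethers may be lost to phosphate at 80 °C, or oxidative addition at the bromide ortho to the bulky siloxy group may be so slow that the ketone enolate condenses with itself.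

Fallback, from 5 and 8 back to 9, with the polarity of the union reversed:
- 5 is converted to its trimethylsilyl enol ether (TMSOTf, Et3N) and brominated with NBS at -78 °C to give 2-bromo-1-(4-(TBSO)-2-((4-(TBSO)benzyl)oxy)phenyl)ethan-1-one F3.
- 8 is borylated (B2pin2, Pd(dppf)Cl2, KOAc, dioxane, 80 °C) to give 2-(2-(TBSO)-5-(1,3-dioxolan-2-yl)phenyl)-4,4,5,5-tetramethyl-1,3,2-dioxaborolane F4.
- Suzuki coupling of the alpha-bromoketone F3 with F4 (Pd(PPh3)4, K3PO4, toluene/H2O, 60 °C) should give 9.

**Step 12.** The electron-rich aldehyde may react only slowly with the stabilised ylide, so that long heating leads to silyl loss or decomposition before the olefination is complete.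

Fallback, from 13 and 17 back to 18, making the same C=C bond by metathesis:
- Aldehyde-selective methylenation of 13 (Zn, CH2I2, Ti(OiPr)4, THF) should give (2R,3S)-7-(TBSO)-2-(4-(TBSO)phenyl)-3-(2-(TBSO)-5-vinylphenyl)chroman-4-one F5.
- Ylide 17 and paraformaldehyde (CH2Cl2, 40 °C) should give 1-(2,4-bis(TBSO)phenyl)prop-2-en-1-one F6.
- Cross-metathesis of F5 with an excess of F6 (second-generation Hoveyda-Grubbs catalyst, CH2Cl2, 40 °C) should give the E-enone 18 under neutral conditions.

**Step 13.** If the medium is not acidic enough, phenoxides form; ring C can then open at C2 with loss of optical purity, or the chalcone can close to a second flavanone. The hindered silyl ether on ring D may also be cleaved only slowly, which lengthens the exposure.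

Fallback, from 13 and 14 to 19, deprotecting the halves separately and making the neutral olefination the last step:
- 13 is desilylated (HF·pyridine, pyridine, THF) to 4-hydroxy-3-((2R,3S)-7-hydroxy-2-(4-hydroxyphenyl)-4-oxochroman-3-yl)benzaldehyde F7.
- 14 and PPh3 (MeCN, 60 °C) give (2-(2,4-dihydroxyphenyl)-2-oxoethyl)triphenylphosphonium chloride F8.
- Aqueous NaHCO3 converts F8 to 1-(2,4-dihydroxyphenyl)-2-(triphenylphosphoranylidene)ethan-1-one F9.
- Wittig reaction of F7 with F9 (THF, 60 °C) should give 19 directly, so that no fluoride ever meets the chalcone.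

## Further compounds

F1 | step 8 | 1-(4-(TBSO)-2-hydroxyphenyl)-2-(2-(TBSO)-5-(1,3-dioxolan-2-yl)phenyl)ethan-1-one | O=C(Cc1cc(C2OCCO2)ccc1O[Si](C)(C)C(C)(C)C)c1ccc(O[Si](C)(C)C(C)(C)C)cc1O
F2 | step 8 | (2S,3R)-7-(TBSO)-2-(4-(TBSO)phenyl)-3-(2-(TBSO)-5-(1,3-dioxolan-2-yl)phenyl)chroman-4-one (enantiomer of 12) | C1COC(O1)c1ccc(O[Si](C)(C)C(C)(C)C)c([C@H]2C(=O)c3ccc(O[Si](C)(C)C(C)(C)C)cc3O[C@@H]2c2ccc(O[Si](C)(C)C(C)(C)C)cc2)c1
F3 | step 6 | 2-bromo-1-(4-(TBSO)-2-((4-(TBSO)benzyl)oxy)phenyl)ethan-1-one | O=C(CBr)c1ccc(O[Si](C)(C)C(C)(C)C)cc1OCc1ccc(O[Si](C)(C)C(C)(C)C)cc1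
F4 | step 6 | 2-(2-(TBSO)-5-(1,3-dioxolan-2-yl)phenyl)-4,4,5,5-tetramethyl-1,3,2-dioxaborolane | CC(C)(C)[Si](C)(C)Oc1ccc(C2OCCO2)cc1B1OC(C)(C)C(C)(C)O1
F5 | step 12 | (2R,3S)-7-(TBSO)-2-(4-(TBSO)phenyl)-3-(2-(TBSO)-5-vinylphenyl)chroman-4-one | C=Cc1ccc(O[Si](C)(C)C(C)(C)C)c([C@@H]2C(=O)c3ccc(O[Si](C)(C)C(C)(C)C)cc3O[C@H]2c2ccc(O[Si](C)(C)C(C)(C)C)cc2)c1
F6 | step 12 | 1-(2,4-bis(TBSO)phenyl)prop-2-en-1-one | C=CC(=O)c1ccc(O[Si](C)(C)C(C)(C)C)cc1O[Si](C)(C)C(C)(C)C
F7 | step 13 | 4-hydroxy-3-((2R,3S)-7-hydroxy-2-(4-hydroxyphenyl)-4-oxochroman-3-yl)benzaldehyde | O=Cc1ccc(O)c([C@@H]2C(=O)c3ccc(O)cc3O[C@H]2c2ccc(O)cc2)c1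
F8 | step 13 | (2-(2,4-dihydroxyphenyl)-2-oxoethyl)triphenylphosphonium chloride | [Cl-].O=C(C[P+](c1ccccc1)(c1ccccc1)c1ccccc1)c1ccc(O)cc1O
F9 | step 13 | 1-(2,4-dihydroxyphenyl)-2-(triphenylphosphoranylidene)ethan-1-one | O=C(C=P(c1ccccc1)(c1ccccc1)c1ccccc1)c1ccc(O)cc1O
A1 | alternative 1 | 1-(4-(TBSO)-2-hydroxyphenyl)-2-(2-(TBSO)-5-(1,3-dioxolan-2-yl)phenyl)ethan-1-one (same structure as F1) | O=C(Cc1cc(C2OCCO2)ccc1O[Si](C)(C)C(C)(C)C)c1ccc(O[Si](C)(C)C(C)(C)C)cc1O
A2 | alternative 1 | (E)-1-(4-(TBSO)-2-hydroxyphenyl)-2-(2-(TBSO)-5-(1,3-dioxolan-2-yl)phenyl)-3-(4-(TBSO)phenyl)prop-2-en-1-one | O=C(/C(=C/c1ccc(O[Si](C)(C)C(C)(C)C)cc1)c1cc(C2OCCO2)ccc1O[Si](C)(C)C(C)(C)C)c1ccc(O[Si](C)(C)C(C)(C)C)cc1O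
A3 | alternative 2 | 7-(TBSO)-3-(2-(TBSO)-5-(1,3-dioxolan-2-yl)phenyl)-4H-chromen-4-one | O=c1c(-c2cc(C3OCCO3)ccc2O[Si](C)(C)C(C)(C)C)coc2cc(O[Si](C)(C)C(C)(C)C)ccc12
A4 | alternative 3 | (E)-1-(2,4-dihydroxyphenyl)-3-(4-hydroxyphenyl)prop-2-en-1-one | O=C(/C=C/c1ccc(O)cc1)c1ccc(O)cc1O
A5 | alternative 3 | racemic 4-(2-(5-((E)-3-(2,4-dihydroxyphenyl)-3-oxoprop-1-en-1-yl)-2-hydroxyphenyl)-3-(2,4-dihydroxyphenyl)-3-oxopropylidene)cyclohexa-2,5-dien-1-one (quinone methide) | O=C1C=CC(=CC(C(=O)c2ccc(O)cc2O)c2cc(/C=C/C(=O)c3ccc(O)cc3O)ccc2O)C=C1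
A6 | alternative 3 | racemic trans-3-(2,4-dihydroxybenzoyl)-5-((E)-3-(2,4-dihydroxyphenyl)-3-oxoprop-1-en-1-yl)-2-(4-hydroxyphenyl)-2,3-dihydrobenzofuran (one enantiomer drawn) | O=C(c1ccc(O)cc1O)[C@@H]1c2cc(/C=C/C(=O)c3ccc(O)cc3O)ccc2O[C@H]1c1ccc(O)cc1
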